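Both five-carbon units of the target end in a C=C(CH3)2 group: the C2''=C3'' bond of the ring B prenyl group and, in latent form, the C3–C2 bond of the pyran fused to ring A. Both are therefore traced back to C-allyl groups set by Claisen rearrangements, and a single twofold cross-metathesis with 2-methyl-2-butene converts them into prenyl groups. The metathesis substrate is the bis-allyl dihydrochalcone, assembled by aldol condensation and conjugate reduction with [(Ph3P)CuH]6, with acetates on O2', O6' and the ring B hydroxyl and a free 4'-hydroxyl, so that the acid closure of the pyran that follows can only use O4'.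

Key step: step 12

Remark on the chemistry: with all three ring A hydroxyls free, O2' as well as O4' could add to the ring A prenyl group, so O2' and O6' are kept as acetates until the pyran is closed; the target has no stereocentre (primed locants refer to ring A, which carries the acyl group at C1'; MOM = methoxymethyl).

Step 1
Reactants: 1 3,4-dihydroxybenzaldehyde; 2 allyl bromide
Product: 3 4-(allyloxy)-3-hydroxybenzaldehyde
Conditions: NaHCO3, NaI (cat.), DMF, 40 °C
Reagents that add atoms: none
Why: Williamson ether synthesis in which hydrogencarbonate ionises only the 4-hydroxyl, the more acidic phenol because it is para to the formyl group, so that the allyl group goes on O4.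

Step 2
Reactants: 3 4-(allyloxy)-3-hydroxybenzaldehyde
Product: 4 4-(allyloxy)-3-(methoxymethoxy)benzaldehyde
Conditions: MOMCl, i-Pr2NEt, CH2Cl2, 0 °C to rt
Reagents that add atoms: chloromethyl methyl ether, COCCl
Why: Alkylation of the remaining phenol with the chloromethyl ether (acetal formation via the oxocarbenium ion) gives a MOM ether that is stable to heat and to base and that fixes which oxygen is methylated in step 4.

Step 3
Reactants: 4 4-(allyloxy)-3-(methoxymethoxy)benzaldehyde
Product: 5 3-allyl-4-hydroxy-5-(methoxymethoxy)benzaldehyde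
Conditions: N,N-diethylaniline, 200 °C, N2
Reagents that add atoms: none
Why: Aromatic Claisen rearrangement, a [3,3]-sigmatropic shift followed by tautomerisation of the dienone, moves the allyl group from O4 to C5, the only free ortho position, and frees the 4-hydroxyl.

Step 4
Reactants: 5 3-allyl-4-hydroxy-5-(methoxymethoxy)benzaldehyde
Product: 6 3-allyl-4-methoxy-5-(methoxymethoxy)benzaldehyde
Conditions: MeI, K2CO3, DMF, rt
Reagents that add atoms: iodomethane, CI
Why: Williamson O-methylation of the single free phenol with carbonate as base places the methoxy group on O4 without ambiguity.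

Step 5
Reactants: 7 2',4',6'-trihydroxyacetophenone; 2 allyl bromide
Product: 8 1-[4-(allyloxy)-2,6-dihydroxyphenyl]ethanone
Conditions: K2CO3 (1 equiv), allyl bromide (1 equiv), acetone, reflux
Reagents that add atoms: none
Why: Williamson ether synthesis with one equivalent of base and halide, selective for the 4'-hydroxyl because it is the most acidic phenol and the only one not hydrogen-bonded to the acetyl carbonyl.

Step 6
Reactants: 8 1-[4-(allyloxy)-2,6-dihydroxyphenyl]ethanone
Product: 9 1-[4-(allyloxy)-2,6-bis(methoxymethoxy)phenyl]ethanone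
Conditions: NaH, MOMCl, DMF, 0 °C to rt
Reagents that add atoms: chloromethyl methyl ether, COCCl
Why: Irreversible deprotonation of both chelated phenols with NaH and O-alkylation with the chloromethyl ether give the bis-MOM ether, which prevents phenoxide formation and flavanone closure in the aldol step.

Step 7
Reactants: 9 1-[4-(allyloxy)-2,6-bis(methoxymethoxy)phenyl]ethanone; 6 3-allyl-4-methoxy-5-(methoxymethoxy)benzaldehyde
Product: 11 (E)-1-[4-(allyloxy)-2,6-bis(methoxymethoxy)phenyl]-3-[3-allyl-4-methoxy-5-(methoxymethoxy)phenyl]prop-2-en-1-one, via racemic β-hydroxy ketone aldol adduct 10 (not isolated)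
Conditions: KOH (aq), EtOH, rt
Reagents that add atoms: none
Why: Claisen–Schmidt condensation, in which the methyl ketone enolate adds to the non-enolisable aldehyde and the aldol adduct loses water by E1cB elimination to the conjugated E-enone, with the MOM ethers, the allyl ether and the allyl group inert to hydroxide at room temperature.

Step 8
Reactants: 11 (E)-1-[4-(allyloxy)-2,6-bis(methoxymethoxy)phenyl]-3-[3-allyl-4-methoxy-5-(methoxymethoxy)phenyl]prop-2-en-1-one
Product: 12 1-[4-(allyloxy)-2,6-bis(methoxymethoxy)phenyl]-3-[3-allyl-4-methoxy-5-(methoxymethoxy)phenyl]propan-1-one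
Conditions: [(Ph3P)CuH]6 (0.4 equiv), H2O, degassed toluene, rt
Reagents that add atoms: none
Why: Conjugate reduction in which the phosphine-stabilised copper hydride delivers hydride to the β-carbon of the enone and water protonates the copper enolate, a soft hydride that leaves the isolated terminal alkene, the aryl allyl ether and the ketone untouched.

Step 9
Reactants: 12 1-[4-(allyloxy)-2,6-bis(methoxymethoxy)phenyl]-3-[3-allyl-4-methoxy-5-(methoxymethoxy)phenyl]propan-1-one
Product: 13 1-[4-(allyloxy)-2,6-dihydroxyphenyl]-3-(3-allyl-5-hydroxy-4-methoxyphenyl)propan-1-one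
Conditions: conc. HCl (cat.), MeOH, 40 °C
Reagents that add atoms: none
Why: Acid-catalysed transacetalisation with methanol cleaves the three MOM ethers, whereas the aryl allyl ether and the terminal alkenes are stable to dilute HCl at this temperature.

Step 10
Reactants: 13 1-[4-(allyloxy)-2,6-dihydroxyphenyl]-3-(3-allyl-5-hydroxy-4-methoxyphenyl)propan-1-one
Product: 14 1-[2,6-diacetoxy-4-(allyloxy)phenyl]-3-(3-acetoxy-5-allyl-4-methoxyphenyl)propan-1-one
Conditions: Ac2O, pyridine, DMAP (cat.), rt
Reagents that add atoms: acetic anhydride, CC(=O)OC(C)=O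
Why: DMAP-catalysed acyl transfer esterifies all three phenols, the hydrogen-bonded 2'- and 6'-hydroxyls included, which installs acid-stable masks on O2' and O6' at the one stage where O4' is still blocked as its allyl ether.

Step 11
Reactants: 14 1-[2,6-diacetoxy-4-(allyloxy)phenyl]-3-(3-acetoxy-5-allyl-4-methoxyphenyl)propan-1-one
Product: 15 1-(2,6-diacetoxy-3-allyl-4-hydroxyphenyl)-3-(3-acetoxy-5-allyl-4-methoxyphenyl)propan-1-one
Conditions: 1,2-dichlorobenzene, 190 °C, sealed tube, N2
Reagents that add atoms: none
Why: Aromatic Claisen rearrangement ([3,3]-sigmatropic shift, then tautomerisation) moves the allyl group from O4' to C3', a single product because C3' and C5' are equivalent by symmetry, and in a neutral, non-nucleophilic solvent the aryl acetates should stay where they are.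

Step 12
Reactants: 15 1-(2,6-diacetoxy-3-allyl-4-hydroxyphenyl)-3-(3-acetoxy-5-allyl-4-methoxyphenyl)propan-1-one; 16 2-methyl-2-butene
Product: 19 1-[2,6-diacetoxy-4-hydroxy-3-(3-methylbut-2-enyl)phenyl]-3-[3-acetoxy-4-methoxy-5-(3-methylbut-2-enyl)phenyl]propan-1-one, via ring A prenyl ring B allyl triacetate 17 (not isolated), via ring A allyl ring B prenyl triacetate 18 (not isolated)
Conditions: RuCl2(=CHPh)(PCy3)(H2IMes) (second-generation Grubbs catalyst, 5 mol %), 1,4-benzoquinone (10 mol %), 2-methyl-2-butene/CH2Cl2 (3:1 v/v), 35 °C, sealed tube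
Reagents that add atoms: none
Why: The ruthenium alkylidene adds to each terminal allyl alkene in a [2+2] cycloaddition, the ruthenacyclobutane opens by cycloreversion, and turnover with 2-methyl-2-butene caps each chain with an isopropylidene unit while propene leaves, which forms the C2''=C3'' bond on ring B and the future C3=C2 bond of the pyran on ring A in the same flask. The closest known reaction type is the ruthenium-catalysed cross-metathesis of allylarenes, ortho-allylphenols included, with 2-methyl-2-butene to give prenylarenes. No ring is closed and no stereocentre or alkene geometry is set, because each new double bond carries two methyl groups at one end. The step needs cross-coupling at both sites instead of homodimerisation, which the large excess of the trisubstituted partner, itself unable to dimerise, should secure. It also needs the double bonds to stay out of conjugation with the rings, which the short reaction time at 35 °C and 1,4-benzoquinone as a trap for ruthenium hydride should secure. The ketone, the aryl acetates, the aryl methyl ether and the free 4'-hydroxyl do not react with the carbene, and the two sites are remote from each other, so 17 and 18 both converge on 19.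

Step 13
Reactants: 19 1-[2,6-diacetoxy-4-hydroxy-3-(3-methylbut-2-enyl)phenyl]-3-[3-acetoxy-4-methoxy-5-(3-methylbut-2-enyl)phenyl]propan-1-one
Product: 20 1-(5,7-diacetoxy-2,2-dimethylchroman-6-yl)-3-[3-acetoxy-4-methoxy-5-(3-methylbut-2-enyl)phenyl]propan-1-one
Conditions: Amberlyst 15 (dry), CH2Cl2, rt
Reagents that add atoms: none
Why: Acid-catalysed intramolecular hydroalkoxylation, in which Markovnikov protonation of the ring A prenyl alkene gives a tertiary cation that is captured by the neighbouring free 4'-hydroxyl in a 6-endo-trig closure to the 2,2-dimethylchroman, while O2' is acetylated and the ring B prenyl group has only methoxy and hydrogen neighbours and returns to the alkene.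

Step 14
Reactants: 20 1-(5,7-diacetoxy-2,2-dimethylchroman-6-yl)-3-[3-acetoxy-4-methoxy-5-(3-methylbut-2-enyl)phenyl]propan-1-one
Product: 21 1-(5,7-dihydroxy-2,2-dimethylchroman-6-yl)-3-[3-hydroxy-4-methoxy-5-(3-methylbut-2-enyl)phenyl]propan-1-one
Conditions: K2CO3, degassed MeOH, 0 °C to rt; then aq NH4Cl
Reagents that add atoms: none
Why: Base-catalysed transesterification with methanol (methanolysis of three aryl acetates) frees the 5-, 7- and ring B hydroxyls under conditions that do not affect the chroman, the prenyl alkene, the ketone or the methyl ether.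

Compound list
1 | 3,4-dihydroxybenzaldehyde | O=Cc1ccc(O)c(O)c1 | starting material
2 | allyl bromide (3-bromoprop-1-ene) | C=CCBr | starting material
3 | 4-(allyloxy)-3-hydroxybenzaldehyde | O=Cc1ccc(OCC=C)c(O)c1 | intermediate
4 | 4-(allyloxy)-3-(methoxymethoxy)benzaldehyde | O=Cc1ccc(OCC=C)c(OCOC)c1 | intermediate
5 | 3-allyl-4-hydroxy-5-(methoxymethoxy)benzaldehyde | O=Cc1cc(CC=C)c(O)c(OCOC)c1 | intermediate
6 | 3-allyl-4-methoxy-5-(methoxymethoxy)benzaldehyde | O=Cc1cc(CC=C)c(OC)c(OCOC)c1 | intermediate
7 | 2',4',6'-trihydroxyacetophenone | CC(=O)c1c(O)cc(O)cc1O | starting material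
8 | 1-[4-(allyloxy)-2,6-dihydroxyphenyl]ethanone | CC(=O)c1c(O)cc(OCC=C)cc1O | intermediate
9 | 1-[4-(allyloxy)-2,6-bis(methoxymethoxy)phenyl]ethanone | CC(=O)c1c(OCOC)cc(OCC=C)cc1OCOC | intermediate
10 | racemic 1-[4-(allyloxy)-2,6-bis(methoxymethoxy)phenyl]-3-[3-allyl-4-methoxy-5-(methoxymethoxy)phenyl]-3-hydroxypropan-1-one | O=C(CC(O)c1cc(CC=C)c(OC)c(OCOC)c1)c1c(OCOC)cc(OCC=C)cc1OCOC | intermediate (not isolated)
11 | (E)-1-[4-(allyloxy)-2,6-bis(methoxymethoxy)phenyl]-3-[3-allyl-4-methoxy-5-(methoxymethoxy)phenyl]prop-2-en-1-one | O=C(/C=C/c1cc(CC=C)c(OC)c(OCOC)c1)c1c(OCOC)cc(OCC=C)cc1OCOC | intermediate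
12 | 1-[4-(allyloxy)-2,6-bis(methoxymethoxy)phenyl]-3-[3-allyl-4-methoxy-5-(methoxymethoxy)phenyl]propan-1-one | O=C(CCc1cc(CC=C)c(OC)c(OCOC)c1)c1c(OCOC)cc(OCC=C)cc1OCOC | intermediate
13 | 1-[4-(allyloxy)-2,6-dihydroxyphenyl]-3-(3-allyl-5-hydroxy-4-methoxyphenyl)propan-1-one | O=C(CCc1cc(CC=C)c(OC)c(O)c1)c1c(O)cc(OCC=C)cc1O | intermediate
14 | 1-[2,6-diacetoxy-4-(allyloxy)phenyl]-3-(3-acetoxy-5-allyl-4-methoxyphenyl)propan-1-one | O=C(CCc1cc(CC=C)c(OC)c(OC(C)=O)c1)c1c(OC(C)=O)cc(OCC=C)cc1OC(C)=O | intermediate
15 | 1-(2,6-diacetoxy-3-allyl-4-hydroxyphenyl)-3-(3-acetoxy-5-allyl-4-methoxyphenyl)propan-1-one | O=C(CCc1cc(CC=C)c(OC)c(OC(C)=O)c1)c1c(OC(C)=O)cc(O)c(CC=C)c1OC(C)=O | intermediate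
16 | 2-methyl-2-butene | CC=C(C)C | starting material
17 | 1-[2,6-diacetoxy-4-hydroxy-3-(3-methylbut-2-enyl)phenyl]-3-(3-acetoxy-5-allyl-4-methoxyphenyl)propan-1-one | O=C(CCc1cc(CC=C)c(OC)c(OC(C)=O)c1)c1c(OC(C)=O)cc(O)c(CC=C(C)C)c1OC(C)=O | intermediate (not isolated)
18 | 1-(2,6-diacetoxy-3-allyl-4-hydroxyphenyl)-3-[3-acetoxy-4-methoxy-5-(3-methylbut-2-enyl)phenyl]propan-1-one | O=C(CCc1cc(CC=C(C)C)c(OC)c(OC(C)=O)c1)c1c(OC(C)=O)cc(O)c(CC=C)c1OC(C)=O | intermediate (not isolated)
19 | 1-[2,6-diacetoxy-4-hydroxy-3-(3-methylbut-2-enyl)phenyl]-3-[3-acetoxy-4-methoxy-5-(3-methylbut-2-enyl)phenyl]propan-1-one | O=C(CCc1cc(CC=C(C)C)c(OC)c(OC(C)=O)c1)c1c(OC(C)=O)cc(O)c(CC=C(C)C)c1OC(C)=O | intermediate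
20 | 1-(5,7-diacetoxy-2,2-dimethylchroman-6-yl)-3-[3-acetoxy-4-methoxy-5-(3-methylbut-2-enyl)phenyl]propan-1-one | O=C(CCc1cc(CC=C(C)C)c(OC)c(OC(C)=O)c1)c1c(OC(C)=O)cc2c(c1OC(C)=O)CCC(C)(C)O2 | intermediate
21 | 1-(5,7-dihydroxy-2,2-dimethylchroman-6-yl)-3-[3-hydroxy-4-methoxy-5-(3-methylbut-2-enyl)phenyl]propan-1-one | COc1c(O)cc(CCC(=O)c2c(O)cc3c(c2O)CCC(C)(C)O3)cc1CC=C(C)C | target

Total step count: 14.
Longest linear sequence: 12 steps (steps 1 to 4 and 7 to 14, from 3,4-dihydroxybenzaldehyde); the ring A branch (steps 5 and 6) joins at step 7.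

Steps most likely to fail

Step 12 (twofold cross-metathesis). The ring A allyl group, wedged between an acetate and a phenol, may turn over more slowly than the ring B site, so that 18 accumulates. The longer exposure would then let ruthenium hydride shift the remaining terminal double bond into conjugation. The fallback sets out from aldehyde 6 and comes back to the route at 18; it separates the two metatheses. Cross-metathesis of 6 alone with 16 (same catalyst) should give 4-methoxy-3-(methoxymethoxy)-5-(3-methylbut-2-enyl)benzaldehyde F1. Condensation of F1 with ketone 9 (KOH, EtOH) should pass through the racemic aldol adduct F2 to the (E)-chalcone F3. [(Ph3P)CuH]6 should reduce F3 to the dihydrochalcone F4, and HCl/MeOH at rt should remove the MOM groups to give the triol F5. Ac2O/pyridine/DMAP should give the triacetate F6, and thermal Claisen rearrangement of F6 should deliver 18. Compound 18 then needs only one cross-metathesis at the ring A site, driven with fresh catalyst, to reach 19.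

Step 13 (closure of the pyran). Protonation of the ring B prenyl group may compete and lead to hydration, double-bond shift or Friedel–Crafts closure onto ring B. The resin may also cleave an acetate in part, which would unmask O2'. The fallback sets out from 19 and comes back at 20; it closes the ring by selenoetherification and then removes selenium reductively. N-(Phenylseleno)phthalimide with a trace of camphorsulfonic acid in CH2Cl2 at −78 °C to 0 °C should give the racemic 3-(phenylselanyl)chroman F7. Only the seleniranium ion on ring A has a hydroxyl (O4') that captures it irreversibly, whereas the one on ring B reverts. Bu3SnH/AIBN in toluene at 80 °C should then replace selenium by hydrogen and give 20.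

Step 5 (mono-O-allylation of the ring A ketone). The ambident phloroglucinol-type phenoxide may be allylated a second time on oxygen or on a ring carbon, which would erode the supply of 8. The fallback sets out from 7 and comes back at 8, and it makes no new compound. It is a Mitsunobu etherification with allyl alcohol, PPh3 and diisopropyl azodicarboxylate in THF at 0 °C. No free phenoxide is generated, and only the non-chelated, most acidic 4'-hydroxyl should be activated as the pronucleophile.

Further compounds
F1 | step 12 | 4-methoxy-3-(methoxymethoxy)-5-(3-methylbut-2-enyl)benzaldehyde | O=Cc1cc(CC=C(C)C)c(OC)c(OCOC)c1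
F2 | step 12 | racemic 1-[4-(allyloxy)-2,6-bis(methoxymethoxy)phenyl]-3-hydroxy-3-[4-methoxy-3-(methoxymethoxy)-5-(3-methylbut-2-enyl)phenyl]propan-1-one | O=C(CC(O)c1cc(CC=C(C)C)c(OC)c(OCOC)c1)c1c(OCOC)cc(OCC=C)cc1OCOC
F3 | step 12 | (E)-1-[4-(allyloxy)-2,6-bis(methoxymethoxy)phenyl]-3-[4-methoxy-3-(methoxymethoxy)-5-(3-methylbut-2-enyl)phenyl]prop-2-en-1-one | O=C(/C=C/c1cc(CC=C(C)C)c(OC)c(OCOC)c1)c1c(OCOC)cc(OCC=C)cc1OCOC
F4 | step 12 | 1-[4-(allyloxy)-2,6-bis(methoxymethoxy)phenyl]-3-[4-methoxy-3-(methoxymethoxy)-5-(3-methylbut-2-enyl)phenyl]propan-1-one | O=C(CCc1cc(CC=C(C)C)c(OC)c(OCOC)c1)c1c(OCOC)cc(OCC=C)cc1OCOC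
F5 | step 12 | 1-[4-(allyloxy)-2,6-dihydroxyphenyl]-3-[3-hydroxy-4-methoxy-5-(3-methylbut-2-enyl)phenyl]propan-1-one | O=C(CCc1cc(CC=C(C)C)c(OC)c(O)c1)c1c(O)cc(OCC=C)cc1O
F6 | step 12 | 1-[2,6-diacetoxy-4-(allyloxy)phenyl]-3-[3-acetoxy-4-methoxy-5-(3-methylbut-2-enyl)phenyl]propan-1-one | O=C(CCc1cc(CC=C(C)C)c(OC)c(OC(C)=O)c1)c1c(OC(C)=O)cc(OCC=C)cc1OC(C)=O
F7 | step 13 | racemic 1-[5,7-diacetoxy-2,2-dimethyl-3-(phenylselanyl)chroman-6-yl]-3-[3-acetoxy-4-methoxy-5-(3-methylbut-2-enyl)phenyl]propan-1-one | O=C(CCc1cc(CC=C(C)C)c(OC)c(OC(C)=O)c1)c1c(OC(C)=O)cc2c(c1OC(C)=O)CC([Se]c1ccccc1)C(C)(C)O2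
F0 | step 5 | none | none
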